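## Structural features

The target is a trans-fused hydroazulene of the daucane type: a cyclopentane (C6–C10) and a cycloheptene (C1–C7) share the C6–C7 bond, and the only ring double bond is the trisubstituted C2=C3 that carries the C3 methyl group. Five stereocentres form one array, C10–C6–C7–C1 with C5 attached to C6: the tertiary carbinol C10 (OH cis to the C7 methyl, isopropyl trans), the fusion methine C6 (H trans to the C7 methyl), the quaternary C7, and the acyloxy carbons C1 (angelate) and C5 (veratrate), both oxygens trans to the C7 methyl; in this numbering the compound is (1R,5S,6S,7S,10R). The fragile parts are the angelate (a Z-enoate that isomerises to the tiglate), the tertiary C10 hydroxyl lying β to C5 (dehydration or retro-aldol whenever C5 is a ketone), the C2=C3 bond lying β,γ to C5 (it can move into conjugation with a C5 ketone) and the allylic C1–O bond. The esters themselves are easy; the real difficulty is the quaternary C7 wedged between C1 and C6, the fusion hydrogen on C6, which must end on the concave face of the bicycle, and the need to tell two secondary hydroxyls and one tertiary hydroxyl apart. The key step exploits the seven-membered ring: C2=C3 and a C5=C6 enol double bond (C5 at the ketone oxidation level) flank the C4 methylene while oxygenated C1 is bonded to quaternary C7. This is the 1,4-cycloheptadiene that a cis-divinylcyclopropane (C3–C4–C5) leaves on Cope rearrangement, and that cyclopropane arises from a vinylcarbene (C3, carrying C2=C1–O) and the C4=C5 bond of an alkoxydiene built on the cyclopentenone ring C6–C10.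

## Logic of the disconnections

24 ⇒ 21 + 22. The C1–O acyl bond is cut first. The Z-enoyl group is the most labile part of 24, so it is attached last; the cut leaves 21, whose only other free hydroxyl is the tertiary one at C10. The forward step must acylate a hindered secondary allylic alcohol without Z-to-E isomerisation and without touching C10–OH.

21 ⇒ 20 ⇒ 18 + 19. The O–Si bond at C1 and then the C5–O acyl bond are cut. The two secondary oxygens are kept apart by the silyl group that C1 carries from the key step onwards, so 18 offers a single acylable hydroxyl (C5) beside the tertiary C10–OH. Forward, the aroylation must stop at C5 and the desilylation must not provoke acyl migration.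

18 ⇒ 16 ⇒ 15. The C3 methyl is traced back through the primary allylic alcohol to the ester: three C–H bonds are exchanged for C–O bonds. The ester is what the carbene of the key step needs, and as an electron-poor substituent it also shields C2=C3 while the other double bond is oxidised. Forward, the ester must be reduced and the allylic C–O bond replaced by C–H with no shift of C2=C3 and in the presence of two free hydroxyls.

15 ⇒ 14. The C5–H bond is cut, so C5 becomes a ketone. The C5 carbinol is 1,3-anti to C10–OH and can be set from it by internal hydride delivery; one stereocentre is removed. The forward step requires that 14 be the trans-fused ketol (C10–OH cis to the C5 carbonyl on the cyclopentane) and that conditions do not dehydrate it.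

14 ⇒ 13 ⇒ 12. The C6–H bond and the C10–O bond are cut, by way of the C6–C10 epoxide, back to the tetrasubstituted C6=C10 enone. Two stereocentres (C6, C10) vanish and only those made in the key step remain. Forward, oxygen must add to the β face of C6=C10 and not to C2=C3, under neutral conditions because C2=C3 is β,γ to the C5 ketone, and the reductive opening must place hydrogen on the α face of C6.

12 ⇒ 10. The C10–isopropyl bond is cut and the carbonyl is transposed from C5 back to C10, which turns the enone into a vinylogous ester (C10 ketone, C5 enol ether). Isopropyl becomes a simple nucleophile and the C5 oxygen returns to the enol ether that the key step leaves. Forward, the nucleophile must choose the vinylogous ester carbonyl over the conjugated ester and must not deprotonate C4 or C1.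

10 ⇒ 4 + 8 (by way of 9). The C1–C7 and C3–C4 bonds are cut. This is the strategic cut: it opens the seven-membered ring, removes both remaining stereocentres and the quaternary carbon, and divides 10 into two achiral pieces of similar size. Forward, it demands site-selective cyclopropanation of C4=C5, a cis arrangement of the two alkenyl groups in 9, catalyst control of absolute configuration, and a concerted [3,3] shift that is not overtaken by zwitterionic ring opening.

4 ⇒ 2 + 3, and 2 ⇒ 1. The C5–C6 sp2–sp2 bond is cut, then the C6–I bond. This reduces the diene to a commodity enone and a commercial stannane. Forward, the coupling must occur at a hindered α-position of an enone and the acid-labile enol ether must survive isolation.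

8 ⇒ 7 ⇒ 5 + 6. The C1=C2 double bond is traced to the C2 carbinol and the C2–C3 bond is cut. Both fragments are commercial, and C1 arrives already oxygenated and silylated. Forward, the elimination must go toward the silyloxymethylene with E geometry, and the vinyldiazo ester must be used cold and promptly.

## Other disconnections considered

Alternative 1: The cut is made at C7–CH3 and at C6–C5, and no ring is opened. Forward, a copper-catalysed enantioselective conjugate addition of Me3Al to 3-[(methoxymethoxy)methyl]cyclopent-2-en-1-one A1 creates the quaternary C7, and the aluminium enolate is trapped at C6 by 3-methylbut-3-enal A2 to give the trans-2,3-disubstituted cyclopentanone A3.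
- In its favour: the quaternary centre comes from stable, cheap reagents without a diazo compound or a dirhodium catalyst, which is better than the chosen plan on safety and cost. The enolate is trapped anti to the larger C7 substituent, so the C6 hydrogen sits on the correct face from the outset; this is better than the chosen plan, where C6 depends on an enolate protonation on the concave face. The C10 ketone of A3 can later take isopropyl anti to the C6 side chain.
- Against it here: no ring is formed. The seven-membered ring must still be closed (for example by metathesis between the methallyl group and an alkene built on C1), C1 must be raised from a CH2O group to a carbinol stereocentre by a separate addition, methyl addition to five-membered enones is usually less selective than to six-membered ones, and C5 is set by substrate control only.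
- Comparison: structurally the chosen plan forms the ring, C1 and C7 and places C2=C3 and both oxygens in one step; mechanistically A3 arises by polar addition and aldol chemistry rather than carbene and pericyclic steps; in step count the alternative is estimated to be several steps longer.

Alternative 2: The cut is the C6–C7 bond, with C7 reconnected to C5, which turns the hydroazulene into a decalin. Forward, Et3Al converts the C5 hydroxyl of the cis-decalin hydroxy mesylate A4 into an aluminium alkoxide; C7 migrates from C5 to C6 anti to the mesylate, ring B contracts and ring A expands, giving the trans-fused hydroazulen-5-one A5.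
- In its favour: the shift is stereospecific (inversion at C6), so the trans ring fusion and the C6 hydrogen are secured by mechanism; on this point it is clearly better than the chosen plan. The decalin framework is available in enantiopure form by an organocatalytic Robinson annulation, the C10 carbinol is already present, and the C5 ketone is placed for the same directed reduction as in the chosen plan (equal on that point).
- Against it here: A4 needs four contiguous stereocentres with the correct relative configuration before the key step. In A5 the carbons C2, C3 and C4 are plain methylenes, so the C3 methyl, the C2=C3 bond and the C1 carbinol must all be introduced from the C1 ketone by dehydrogenation, methyl addition, a second dehydrogenation and reduction.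
- Comparison: the chosen plan delivers C1–O, C2=C3 and the C3 carbon substituent directly from the key step; the alternative is mechanistically more reliable but markedly longer.

Alternative 3: The cut is the C9–C10 bond of the cyclopentanone. Forward, a cationic rhodium diphosphine catalyst such as [Rh(dppe)]ClO4 adds the aldehyde C–H of the 4-pentenal A6 across its vinyl group (acyl C–H oxidative addition, hydrometalation, reductive elimination) and closes the five-membered ring as the ketone A7.
- In its favour: the reaction is catalytic, atom-economical and well established for 4-pentenals, including those with a quaternary β-carbon. It needs no diazo compound and only an achiral ligand, which is better than the chosen plan on reagent cost. The C6/C7 relationship is fixed before the ring closes. It is equal to the chosen plan in resting on a rhodium-catalysed ring-forming event.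
- Against it here: the key step forms one bond and one ring and no stereocentre, so the vicinal C6/C7 pair must be made beforehand in an acyclic precursor. The aldehyde α-carbon C6 can epimerise, and decarbonylation competes. The whole seven-membered ring with C1–O, C2=C3 and C5–O remains to be built from two CH2O groups.
- Comparison: the chosen plan forms the seven-membered ring, the quaternary carbon and two stereocentres in its key step; the alternative is strategically weaker and longer, though operationally simpler at its key step.

Key step: step 5

Conventions: C1–C7 is the seven-membered ring and C6–C10 the five-membered ring (C1 bears the allylic oxygen, C3 the one-carbon substituent, C5 the second oxygen, C10 the isopropyl group); β is the face of the C7 methyl group and α the opposite face.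

Assumption: the sense of induction of the dirhodium prolinate is taken from its behaviour with donor/acceptor carbenes and terminal alkenes, where the (S)-catalyst gives the (1R,2S)-1,2-diarylcyclopropanecarboxylate; applied to 9 this calls for tetrakis[(S)-N-(4-dodecylbenzenesulfonyl)prolinato]dirhodium, Rh2(S-DOSP)4, and the antipodal catalyst is used unchanged if the 1,1-disubstituted enol ether responds in the opposite sense.

## Route

Step 1
Reactants: 1 3-methylcyclopent-2-en-1-one
Product: 2 2-iodo-3-methylcyclopent-2-en-1-one
Conditions: I2, pyridine–CH2Cl2, 0 °C to rt
Reagents that add atoms: iodine [I][I]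
Why: α-Iodination of an enone by conjugate addition of pyridine, iodination of the enolate and elimination; no stereocentre is formed.

Step 2
Reactants: 2 2-iodo-3-methylcyclopent-2-en-1-one; 3 tributyl(1-ethoxyvinyl)stannane
Product: 4 2-(1-ethoxyvinyl)-3-methylcyclopent-2-en-1-one
Conditions: Pd2(dba)3 (2.5 mol %), AsPh3 (10 mol %), CuI (10 mol %), NMP, rt to 45 °C; KF work-up, Et3N-deactivated silica
Reagents that add atoms: none
Why: Stille coupling of an α-iodoenone with an alkoxyvinylstannane, for which the soft arsine ligand and the copper co-catalyst are the usual accelerants; the enol ether is kept base-buffered to avoid hydrolysis to the methyl ketone.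

Step 3
Reactants: 5 methyl diazoacetate; 6 (tert-butyldimethylsilyloxy)acetaldehyde
Product: 7 methyl 4-(tert-butyldimethylsilyloxy)-2-diazo-3-hydroxybutanoate (racemic)
Conditions: DBU (10 mol %), MeCN, 0 °C to rt
Reagents that add atoms: none
Why: Base-catalysed aldol-type addition of the diazo carbon to the aldehyde; the carbinol centre is racemic and is destroyed in step 4.

Step 4
Reactants: 7 methyl 4-(tert-butyldimethylsilyloxy)-2-diazo-3-hydroxybutanoate
Product: 8 methyl (E)-4-(tert-butyldimethylsilyloxy)-2-diazobut-3-enoate
Conditions: POCl3, Et3N, CH2Cl2, 0 °C; kept cold in solution and used at once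
Reagents that add atoms: none
Why: Dehydration through the dichlorophosphate, with elimination toward the silyloxymethylene to give the conjugated enol silyl ether as the E isomer; cold handling prevents electrocyclisation of the vinyldiazo ester to a pyrazole.

Step 5
Reactants: 4 2-(1-ethoxyvinyl)-3-methylcyclopent-2-en-1-one; 8 methyl (E)-4-(tert-butyldimethylsilyloxy)-2-diazobut-3-enoate
Product: 10 hydroazulene diene ester (1R,7S; C1 OTBS α; C2=C3 with CO2Me on C3; C5=C6 ethyl enol ether; C7 methyl β; C10 ketone), via cis-divinylcyclopropane 9 (not isolated)
Conditions: Rh2(S-DOSP)4 (1 mol %), hexanes–PhMe, −40 °C, 8 added over 2 h; then PhMe, 80 °C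
Reagents that add atoms: none
Why: The dirhodium carboxylate converts 8 into a donor/acceptor vinylcarbene, which adds in a concerted (2+1) manner to the most electron-rich and least hindered double bond of 4, the 1-ethoxyvinyl C4=C5 bond, giving cyclopropane 9 with the silyloxyvinyl group on C3 cis to the cyclopentenyl group on C5. 9 then undergoes a [3,3] sigmatropic (Cope) shift through the boat transition state in which both alkenyl groups are folded over the three-membered ring, so that C1–C7 forms as C3–C5 breaks. The closest known reaction type is the tandem cyclopropanation/Cope rearrangement (formal 4+3 annulation) of vinyldiazoacetates with dienes, which covers alkoxy- and siloxy-dienes and 1-vinyl-2-methylcycloalkenes that form a methyl-bearing quaternary carbon. The three-membered ring closes by carbene addition and the seven-membered ring closes by the sigmatropic shift itself, with release of cyclopropane strain paying for the quaternary C7. The relative configuration of C1 and C7 follows from the E enol ether and the boat: the silyloxy group on C1 and the ring methylene C8 on C7 point outward and end cis, so C1–O is trans to the inward C7 methyl. The absolute configuration follows from the catalyst, because the boat can form only on the face of 9 that carries both alkenyl groups, so the sense of the cyclopropanation is relayed to C1 and C7. The step needs site selectivity (secured by the enol ether against the tetrasubstituted enone bond and the carbonyl), cis selectivity (donor/acceptor carbenes place an alkene substituent next to the donor group; here the cyclopentenyl group competes with ethoxy) and enantiofacial selectivity. Hydrocarbon solvent and low temperature keep the alkoxy/ester-substituted cyclopropane from opening to a zwitterion, which would erase the stereochemical information, and heat is applied only after the carbene is consumed, to drive the Cope step slowed by the inward methyl.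

Step 6
Reactants: 10 hydroazulene diene ester
Product: 12 C5 enone ester (C1 OTBS α; C2=C3 with CO2Me on C3; C5 ketone; C6=C10 with isopropyl on C10; C7 methyl β), via tertiary allylic alcohol 11 (not isolated)
Conditions: i-PrMgCl, CeCl3, THF, −78 °C; then 1 M HCl, THF, 0 °C
Reagents that add atoms: isopropylmagnesium chloride CC(C)[Mg]Cl; water O
Why: Stork–Danheiser transposition: the weakly basic organocerium reagent adds 1,2 to the vinylogous ester carbonyl C10 faster than to the conjugated ester at −78 °C and without enolisation, and acid then ionises the tertiary allylic alcohol with help from the enol ether and hydrolyses it to the C5 ketone with C6=C10. The transient C10 carbinol centre is lost, so its configuration is irrelevant.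

Step 7
Reactants: 12 C5 enone ester
Product: 13 β-epoxy ketone (C6–C10 epoxide on the β face; C5 ketone; C3 ester; C1 OTBS α)
Conditions: dimethyldioxirane, acetone–CH2Cl2, 0 °C to rt
Reagents that add atoms: dimethyldioxirane CC1(C)OO1
Why: Electrophilic epoxidation by a dioxirane under neutral conditions: the tetrasubstituted C6=C10 bond is the most electron-rich alkene left, because C2=C3 is deactivated by the ester and screened by the silyl ether, and no base is present that could move C2=C3 into conjugation with the C5 ketone. Oxygen should add to the convex β face, syn to the C7 methyl, because the α face is covered by the fold of the seven-membered ring (C1 and its silyl ether); this sets C10–O β.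

Step 8
Reactants: 13 β-epoxy ketone
Product: 14 trans-fused ketol (C10 OH β and isopropyl α; C6 H α; C5 ketone; C3 ester; C1 OTBS α)
Conditions: SmI2, THF–MeOH, −90 to −78 °C
Reagents that add atoms: none
Why: Reduction of an α,β-epoxy ketone by SmI2 (ketyl formation, cleavage of the C6–O bond, second electron transfer to a trivalent samarium enolate) keeps the C10–O bond and its β configuration, and the enoate is not reduced without stronger activation. C6 is set on protonation of the enolate: with samarium bridging the C10 alkoxide and the C5 enolate oxygen, C5 stays inside the six-membered chelate only if it moves to the β face, so the proton should enter from the α face and give the trans-fused ketol, which is also the more stable epimer (C5 trans to isopropyl, hydrogen bond to C10–OH).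

Step 9
Reactants: 14 trans-fused ketol
Product: 15 diol ester (C5 OH α; C10 OH β; C6 H α; C3 ester; C1 OTBS α)
Conditions: Me4NBH(OAc)3, MeCN–AcOH, −30 to 0 °C
Reagents that add atoms: none
Why: Evans–Saksena reduction: the tertiary C10 hydroxyl exchanges an acetate on boron and delivers hydride intramolecularly to the β face of the C5 carbonyl through a six-membered transition state, which gives the 1,3-anti diol (C5–OH α). The reagent reduces neither the ester nor carbonyl groups that lack a directing hydroxyl.

Step 10
Reactants: 15 diol ester
Product: 16 triol (C3 CH2OH; C5 OH α; C10 OH β; C1 OTBS α)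
Conditions: i-Bu2AlH, CH2Cl2, −78 to −20 °C; aqueous potassium sodium tartrate
Reagents that add atoms: none
Why: 1,2-Reduction of the conjugated ester by the aluminium hydride; the two hydroxyls only consume reagent as aluminates, and the silyl ether, the alkene and all stereocentres are untouched.

Step 11
Reactants: 16 triol
Product: 18 C3-methyl diol (C2=C3 with methyl on C3; C5 OH α; C10 OH β; C1 OTBS α), via allylic mesylate 17 (not isolated)
Conditions: MsCl (1.1 equiv), Et3N, THF, −40 °C; then LiEt3BH, −40 to 0 °C
Reagents that add atoms: none
Why: Two-stage allylic deoxygenation: the unhindered primary allylic hydroxyl is sulfonylated much faster than the secondary C5–OH beside the ring fusion (the tertiary C10–OH is inert), and hydride then displaces the primary mesylate by SN2 so that C2=C3 stays in place.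

Step 12
Reactants: 18 C3-methyl diol; 19 3,4-dimethoxybenzoyl chloride
Product: 20 C5 veratrate (C5 O-veratroyl α; C10 OH β; C1 OTBS α)
Conditions: Et3N, DMAP (20 mol %), CH2Cl2, 0 °C to rt
Reagents that add atoms: none
Why: Nucleophile-catalysed acylation of the only secondary hydroxyl; the tertiary C10–OH does not react under these conditions, and C5 keeps its configuration because its C–O bond is not broken.

Step 13
Reactants: 20 C5 veratrate
Product: 21 C1 alcohol (C1 OH α; C5 O-veratroyl α; C10 OH β)
Conditions: HF·pyridine, pyridine–THF, 0 °C to rt
Reagents that add atoms: none
Why: Fluoride-mediated cleavage of the secondary silyl ether under buffered, weakly acidic conditions that leave the aryl ester in place and generate no alkoxide that could trigger acyl migration.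

Step 14
Reactants: 21 C1 alcohol; 22 angelic acid ((Z)-2-methylbut-2-enoic acid)
Product: 24 CNP0142353.1 (1R,5S,6S,7S,10R; C1 O-angeloyl α; C5 O-veratroyl α; C6 H α; C7 methyl β; C10 OH β), via mixed anhydride 23 (not isolated)
Conditions: 22, 2,4,6-trichlorobenzoyl chloride, Et3N, PhMe, rt; then 21, PhMe, 80 °C
Reagents that add atoms: none
Why: Yamaguchi-type mixed anhydride esterification: the alcohol attacks the less hindered angeloyl carbonyl of 23, and since no nucleophilic catalyst is present the Z geometry is not eroded by addition–elimination. The tertiary C10–OH remains free and C1 keeps its configuration.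

## Compound list

1 | 3-methylcyclopent-2-en-1-one | CC1=CC(=O)CC1 | starting material
2 | 2-iodo-3-methylcyclopent-2-en-1-one | CC1=C(I)C(=O)CC1 | intermediate
3 | tributyl(1-ethoxyvinyl)stannane | C=C(OCC)[Sn](CCCC)(CCCC)CCCC | starting material
4 | 2-(1-ethoxyvinyl)-3-methylcyclopent-2-en-1-one | C=C(OCC)C1=C(C)CCC1=O | intermediate
5 | methyl diazoacetate | COC(=O)C=[N+]=[N-] | starting material
6 | (tert-butyldimethylsilyloxy)acetaldehyde | CC(C)(C)[Si](C)(C)OCC=O | starting material
7 | methyl 4-(tert-butyldimethylsilyloxy)-2-diazo-3-hydroxybutanoate (racemic) | COC(=O)C(=[N+]=[N-])C(O)CO[Si](C)(C)C(C)(C)C | intermediate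
8 | methyl (E)-4-(tert-butyldimethylsilyloxy)-2-diazobut-3-enoate | COC(=O)C(=[N+]=[N-])/C=C/O[Si](C)(C)C(C)(C)C | intermediate
9 | methyl (1S,2R)-1-[(E)-2-(tert-butyldimethylsilyloxy)vinyl]-2-ethoxy-2-(2-methyl-5-oxocyclopent-1-en-1-yl)cyclopropane-1-carboxylate (cis-divinylcyclopropane; not isolated) | COC(=O)[C@]1(/C=C/O[Si](C)(C)C(C)(C)C)C[C@@]1(OCC)C2=C(C)CCC2=O | intermediate
10 | hydroazulene diene ester: (1R,7S); C1 OTBS α, C2=C3 with CO2Me on C3, C5=C6 ethyl enol ether, C7 methyl β, C10 ketone | CC(C)(C)[Si](C)(C)O[C@@H]1C=C(C(=O)OC)CC(OCC)=C2[C@]1(C)CCC2=O | intermediate
11 | tertiary allylic alcohol: 10 with C10 as C(OH)(isopropyl), both C10 epimers; not isolated | CC(C)(C)[Si](C)(C)O[C@@H]1C=C(C(=O)OC)CC(OCC)=C2[C@]1(C)CCC2(O)C(C)C | intermediate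
12 | C5 enone ester: C1 OTBS α, C2=C3 with CO2Me on C3, C5 ketone, C6=C10 with isopropyl on C10, C7 methyl β | CC(C)(C)[Si](C)(C)O[C@@H]1C=C(C(=O)OC)CC(=O)C=2[C@]1(C)CCC=2C(C)C | intermediate
13 | β-epoxy ketone: 12 with a C6–C10 epoxide on the β face | CC(C)(C)[Si](C)(C)O[C@@H]1C=C(C(=O)OC)CC(=O)[C@@]23[C@]1(C)CC[C@@]2(O3)C(C)C | intermediate
14 | trans-fused ketol: C10 OH β and isopropyl α, C6 H α, C5 ketone, C3 ester, C1 OTBS α | CC(C)(C)[Si](C)(C)O[C@@H]1C=C(C(=O)OC)CC(=O)[C@@H]2[C@]1(C)CC[C@@]2(O)C(C)C | intermediate
15 | diol ester: 14 with C5 reduced to the α alcohol | CC(C)(C)[Si](C)(C)O[C@@H]1C=C(C(=O)OC)C[C@H](O)[C@@H]2[C@]1(C)CC[C@@]2(O)C(C)C | intermediate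
16 | triol: 15 with C3 CH2OH in place of the ester | CC(C)(C)[Si](C)(C)O[C@@H]1C=C(CO)C[C@H](O)[C@@H]2[C@]1(C)CC[C@@]2(O)C(C)C | intermediate
17 | allylic mesylate of 16 at the primary hydroxyl (not isolated) | CC(C)(C)[Si](C)(C)O[C@@H]1C=C(COS(C)(=O)=O)C[C@H](O)[C@@H]2[C@]1(C)CC[C@@]2(O)C(C)C | intermediate
18 | C3-methyl diol: C2=C3 with methyl on C3, C5 OH α, C10 OH β, C1 OTBS α | CC(C)(C)[Si](C)(C)O[C@@H]1C=C(C)C[C@H](O)[C@@H]2[C@]1(C)CC[C@@]2(O)C(C)C | intermediate
19 | 3,4-dimethoxybenzoyl chloride (veratroyl chloride) | COc1ccc(C(=O)Cl)cc1OC | starting material
20 | C5 veratrate: 18 acylated at C5–O | CC(C)(C)[Si](C)(C)O[C@@H]1C=C(C)C[C@H](OC(=O)c2ccc(OC)c(OC)c2)[C@@H]2[C@]1(C)CC[C@@]2(O)C(C)C | intermediate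
21 | C1 alcohol: 20 without the silyl group | O[C@@H]1C=C(C)C[C@H](OC(=O)c2ccc(OC)c(OC)c2)[C@@H]2[C@]1(C)CC[C@@]2(O)C(C)C | intermediate
22 | angelic acid, (Z)-2-methylbut-2-enoic acid | C/C=C(/C)C(=O)O | starting material
23 | angelic 2,4,6-trichlorobenzoic anhydride (not isolated) | C/C=C(/C)C(=O)OC(=O)c1c(Cl)cc(Cl)cc1Cl | intermediate
24 | CNP0142353.1: (1R,5S,6S,7S,10R); C1 O-angeloyl α, C2=C3 with methyl on C3, C5 O-veratroyl α, C6 H α, C7 methyl β, C10 OH β and isopropyl α | C/C=C(/C)C(=O)O[C@@H]1C=C(C)C[C@H](OC(=O)c2ccc(OC)c(OC)c2)[C@@H]2[C@]1(C)CC[C@@]2(O)C(C)C | target

## Step count and least certain steps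

Total step count: 14. Longest linear sequence: 12 steps (steps 1, 2 and 5–14; the diazo branch, steps 3 and 4, is equally long up to step 5).

Step 5 (key step). Three processes may go wrong.
- The strongly donor-substituted silyloxyvinyl carbene may be attacked by the enol ether at its vinylogous terminus C1 instead of at the carbene carbon, and the diazo ester may cyclise to a pyrazole before it meets the catalyst.
- The cyclopropanation of the 1,1-disubstituted enol ether may place ethoxy rather than the cyclopentenyl group next to the alkenyl group. The trans isomer reaches the boat only through ring opening of the alkoxy/ester cyclopropane to a zwitterion, which erases the configuration set by the catalyst (loss of enantiomeric purity) and can also close to a five-membered ring.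
- The inward methyl slows the Cope step, so heating is needed, and heating favours the same leakage.

Fallback: the oxygen donor on the carbene is changed from an enol silyl ether to an enol ester, which is less donating, closer to the classical well-behaved vinylcarbenes and gives a more robust diazo compound. The fallback sets out from 4 and returns at 10. Methyl 4-oxobutanoate F1 is converted with isopropenyl acetate and catalytic TsOH into methyl (E)-4-acetoxybut-3-enoate F2 (E isomer separated). Diazo transfer (p-acetamidobenzenesulfonyl azide, DBU, MeCN, 0 °C) gives methyl (E)-4-acetoxy-2-diazobut-3-enoate F3. Reaction of F3 with 4 under the conditions of step 5 should give the acetoxy cis-divinylcyclopropane F4 and from it the C1 acetate F5. Methanolysis (K2CO3, MeOH, 0 °C) gives the C1 alcohol F6, and silylation (TBSOTf, 2,6-lutidine, CH2Cl2, −78 °C) gives 10.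

Step 7. Oxygen transfer may be poorly face-selective, may be slow at the hindered tetrasubstituted enone, or may reach C2=C3.

Fallback: the epoxide is placed by a hydroxyl group instead of by the shape of the bicycle. It sets out from 12 and returns at 13. Corey–Bakshi–Shibata reduction of 12 with the (S)-2-methyl oxazaborolidine and catecholborane (PhMe, −40 °C; the tetrasubstituted alkenyl group is the large substituent) delivers hydride to the α face and gives the β allylic alcohol F7. Directed epoxidation (VO(acac)2, t-BuOOH, CH2Cl2, 0 °C) places oxygen syn to the hydroxyl and gives the β-epoxy alcohol F8; the ester-bearing C2=C3 is inert to this reagent. Dess–Martin oxidation (NaHCO3, CH2Cl2) returns the C5 ketone and gives 13.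

Step 8. The samarium enolate may be protonated on the convex β face, which gives the cis-fused C6 epimer. Base equilibration of the ketol is not a safe remedy, because enolisation invites retro-aldol cleavage, dehydration and migration of C2=C3.

Fallback: the hydrogen is delivered to C6 by a stereospecific 1,2-hydride shift instead of by protonation. It sets out from 12 and returns at 14. 12 is converted as described for step 7 into the allylic alcohol F7 and the epoxy alcohol F8. In F8 the C5 hydrogen lies anti to the C6–O bond of the β epoxide. Treatment with TMSOTf and i-Pr2NEt (CH2Cl2, −78 °C) should induce a semipinacol rearrangement: hydride migrates from C5 to the α face of C6 with inversion as the C6–O bond breaks, C5 becomes the ketone and C10–O stays β, giving the C10 trimethylsilyl ether F9 of the trans-fused ketol. Citric acid in MeOH removes the tertiary trimethylsilyl group and gives 14.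

Step 6. The isopropyl nucleophile may add to the conjugated ester (1,2 or 1,4) or act as a base at C4–H or C1–H, with loss of chemoselectivity or of the C1 configuration.

Fallback: the isopropyl group is introduced before the ester exists. It sets out from 4 and returns at 12. 1,2-Addition of i-PrMgCl/CeCl3 to 4 (THF, −78 °C, NaHCO3 work-up) gives the racemic tertiary alcohol F10, which is silylated with N-(trimethylsilyl)imidazole to the trimethylsilyl ether F11. Reaction of F11 with 8 under the conditions of step 5 should give the cyclopropane F12 and, after the Cope shift, the cycloheptadiene F13 as a pair of C10 epimers. Treatment with 1 M HCl in THF at 0 °C removes the silyl group, ionises C10 and hydrolyses the enol ether, so both epimers converge on 12.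

Step 11. The secondary C5 hydroxyl may be sulfonylated as well, or hydride may be delivered in an SN2′ sense with shift of the double bond to the exocyclic position.

Fallback: the allylic C–O bond is cleaved through a π-allylpalladium intermediate, which removes the need for selective activation. It sets out from 16 and returns at 18. Acetylation (Ac2O, pyridine, DMAP, CH2Cl2) gives the diacetate F14 (primary allylic and C5 acetates; the tertiary hydroxyl stays free). Pd(PPh3)4 with LiEt3BH in THF (0 °C to rt) should deliver hydride to the less hindered exocyclic terminus of the allyl complex, giving the C3 methyl group with C2=C3 in place, while excess hydride cleaves the C5 acetate back to the alcohol, giving 18.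

## Further compounds

F1 | step 5 | methyl 4-oxobutanoate | COC(=O)CCC=O
F2 | step 5 | methyl (E)-4-acetoxybut-3-enoate | COC(=O)C/C=C/OC(C)=O
F3 | step 5 | methyl (E)-4-acetoxy-2-diazobut-3-enoate | COC(=O)C(=[N+]=[N-])/C=C/OC(C)=O
F4 | step 5 | methyl 1-[(E)-2-acetoxyvinyl]-2-ethoxy-2-(2-methyl-5-oxocyclopent-1-en-1-yl)cyclopropane-1-carboxylate, alkenyl groups cis (not isolated) | COC(=O)[C@]1(/C=C/OC(C)=O)C[C@@]1(OCC)C2=C(C)CCC2=O
F5 | step 5 | C1 acetate analogue of 10 (C1 OAc α) | CC(=O)O[C@@H]1C=C(C(=O)OC)CC(OCC)=C2[C@]1(C)CCC2=O
F6 | step 5 | C1 alcohol analogue of 10 (C1 OH α) | O[C@@H]1C=C(C(=O)OC)CC(OCC)=C2[C@]1(C)CCC2=O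
F7 | step 7 | β allylic alcohol: 12 with C5 reduced to the β alcohol | CC(C)(C)[Si](C)(C)O[C@@H]1C=C(C(=O)OC)C[C@@H](O)C=2[C@]1(C)CCC=2C(C)C
F8 | step 7 | β-epoxy alcohol: F7 with a C6–C10 epoxide on the β face | CC(C)(C)[Si](C)(C)O[C@@H]1C=C(C(=O)OC)C[C@@H](O)[C@@]23[C@]1(C)CC[C@@]2(O3)C(C)C
F9 | step 8 | C10 trimethylsilyl ether of ketol 14 | CC(C)(C)[Si](C)(C)O[C@@H]1C=C(C(=O)OC)CC(=O)[C@@H]2[C@]1(C)CC[C@@]2(O[Si](C)(C)C)C(C)C
F10 | step 6 | 2-(1-ethoxyvinyl)-1-isopropyl-3-methylcyclopent-2-en-1-ol (racemic) | C=C(OCC)C1=C(C)CCC1(O)C(C)C
F11 | step 6 | trimethylsilyl ether of F10 (racemic) | C=C(OCC)C1=C(C)CCC1(O[Si](C)(C)C)C(C)C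
F12 | step 6 | cis-divinylcyclopropane from F11 and 8, both C10 epimers (not isolated) | COC(=O)[C@]1(/C=C/O[Si](C)(C)C(C)(C)C)C[C@@]1(OCC)C2=C(C)CCC2(O[Si](C)(C)C)C(C)C
F13 | step 6 | C10 trimethylsilyl ether of 11, both C10 epimers | CC(C)(C)[Si](C)(C)O[C@@H]1C=C(C(=O)OC)CC(OCC)=C2[C@]1(C)CCC2(O[Si](C)(C)C)C(C)C
F14 | step 11 | diacetate of 16 (primary allylic and C5 acetates) | CC(C)(C)[Si](C)(C)O[C@@H]1C=C(COC(C)=O)C[C@H](OC(C)=O)[C@@H]2[C@]1(C)CC[C@@]2(O)C(C)C
A1 | alternative 1 | 3-[(methoxymethoxy)methyl]cyclopent-2-en-1-one | COCOCC1=CC(=O)CC1
A2 | alternative 1 | 3-methylbut-3-enal | CC(=C)CC=O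
A3 | alternative 1 | trans-2-(1-hydroxy-3-methylbut-3-en-1-yl)-3-[(methoxymethoxy)methyl]-3-methylcyclopentan-1-one | COCOC[C@@]1(C)CCC(=O)[C@@H]1[C@@H](O)CC(C)=C
A4 | alternative 2 | cis-decalin hydroxy mesylate (C1 dioxolane, C5 hydroxyl, C6 mesylate, C10 triethylsilyl ether and isopropyl) | O1CCOC12CCC[C@]3(O)[C@@H](OS(C)(=O)=O)[C@](O[Si](CC)(CC)CC)(C(C)C)CC[C@]23C
A5 | alternative 2 | trans-fused hydroazulen-5-one (C1 dioxolane, C10 triethylsilyl ether) | O1CCOC12CCCC(=O)[C@@H]3[C@]2(C)CC[C@@]3(O[Si](CC)(CC)CC)C(C)C
A6 | alternative 3 | 2-[(tert-butyldimethylsilyloxy)methyl]-3-[(4-methoxybenzyloxy)methyl]-3-methylpent-4-enal | C=C[C@](C)(COCc1ccc(OC)cc1)[C@@H](CO[Si](C)(C)C(C)(C)C)C=O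
A7 | alternative 3 | trans-2-[(tert-butyldimethylsilyloxy)methyl]-3-[(4-methoxybenzyloxy)methyl]-3-methylcyclopentan-1-one | O=C1CC[C@](C)(COCc2ccc(OC)cc2)[C@H]1CO[Si](C)(C)C(C)(C)C
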